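**Strategy.** Everything rests on building the γ-butyrolactone ring from an enantiopure (Z)-alkenyl p-tolyl sulfoxide and dichloroketene. In one operation this sulfonium [3,3] rearrangement/lactonization (Marino reaction) forms the C3–C4 bond (lactone α-carbon to the benzyl-bearing CH) and the ring O–C5 bond, while relaying chirality from sulfur to C4. It exploits the lactone's adjacent ring atoms C4 (stereogenic CH) and C5 (OCH2), which map onto the two alkene carbons of the vinyl sulfoxide, sulfur marking C5. The precursor is (R,Z)-ArCH2CH=CH–S(O)Tol (Ar = 3,4-dimethoxyphenyl); chlorine and sulfur are then removed reductively and the 3-hydroxy-4-methoxybenzyl group is added trans by aldol addition and hydrogenolysis.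

Key step: step 4

Remark on the chemistry: the facial sense of the sulfur-to-carbon chirality transfer is assigned from the chair model with p-tolyl pseudo-equatorial, not from a recalled experimental correlation; the (R)-sulfur/(Z)-alkene pairing is chosen on that basis. The target is (3R,4R), trans.

**Step 1**
Reactants: 1 3,4-dimethoxybenzyl bromide; 2 ethynylmagnesium bromide
Product: 3 1,2-dimethoxy-4-(prop-2-yn-1-yl)benzene
Conditions: 2 (2.5 equiv, 0.5 M in THF), CuCl (10 mol %), THF, 0 °C to reflux; aq. NH4Cl
Reagents that add atoms: none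
Why: Copper-catalysed Kumada-type sp3–sp coupling of the benzylic bromide with the alkynyl Grignard reagent should give the skipped aryl alkyne, the excess of acetylide keeping a second benzylation in check; no stereocentre is formed.

**Step 2**
Reactants: 3 1,2-dimethoxy-4-(prop-2-yn-1-yl)benzene; 4 (1R,2S,5R)-menthyl (S)-p-toluenesulfinate
Product: 6 (S)-1,2-dimethoxy-4-[3-(p-tolylsulfinyl)prop-2-yn-1-yl]benzene, via alkynylmagnesium bromide 5 (not isolated)
Conditions: EtMgBr (1.0 equiv), THF, 0 °C to rt; then inverse addition to 4, toluene, −20 °C; aq. NH4Cl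
Reagents that add atoms: none
Why: Andersen sulfoxide synthesis: the alkynyl Grignard reagent displaces mentholate at sulfur with inversion, so the sulfur configuration comes from the diastereomerically pure sulfinate (descriptor S because alkynyl outranks p-tolyl).

**Step 3**
Reactants: 6 (S)-1,2-dimethoxy-4-[3-(p-tolylsulfinyl)prop-2-yn-1-yl]benzene
Product: 7 (R,Z)-1,2-dimethoxy-4-[3-(p-tolylsulfinyl)prop-2-en-1-yl]benzene
Conditions: H2 (1 atm), RhCl(PPh3)3 (5 mol %), benzene, rt
Reagents that add atoms: none
Why: Homogeneous syn-hydrogenation with Wilkinson's catalyst adds one H2 to the alkyne and should stop at the hindered, electron-poor (Z)-alkenyl sulfoxide; sulfur is untouched and its descriptor becomes R only because p-tolyl outranks alkenyl.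

**Step 4**
Reactants: 7 (R,Z)-1,2-dimethoxy-4-[3-(p-tolylsulfinyl)prop-2-en-1-yl]benzene; 8 trichloroacetyl chloride
Product: 12 (4S)-3,3-dichloro-4-(3,4-dimethoxybenzyl)-5-(p-tolylthio)dihydrofuran-2(3H)-one, via dichloroketene 9 (not isolated), via acyloxysulfonium enolate 10 (not isolated), via thionium carboxylate 11 (not isolated)
Conditions: 8 (2.5 equiv, slow addition), Zn–Cu couple, Et2O, reflux
Reagents that add atoms: none
Why: Zinc dechlorinates 8 to dichloroketene 9, whose carbonyl carbon is attacked by the sulfoxide oxygen of 7 to give the acyloxysulfonium enolate 10; a charge-accelerated [3,3]-sigmatropic shift across the C=C–S–O–C=C array then forms the C3–C4 bond and breaks S–O, and the carboxylate of the resulting thionium ion 11 adds to the sulfur-bearing carbon to form the ring O–C5 bond. The closest known reaction type is the Marino lactonization of enantiopure 1-alkenyl aryl sulfoxides with dichloroketene, an additive Pummerer reaction. The one ring closes by 5-exo-trig attack of carboxylate oxygen on the C=S+ carbon. C4 is set by sulfur-to-carbon chirality transfer in a chair-like transition state with p-tolyl pseudo-equatorial and the sulfur lone pair facing the cis CH2Ar group, so the enolate reaches one face of the (Z)-alkene and the (R)-sulfoxide should give the 4S product (R once Cl and S are gone); C5 should form mainly trans to C4 under substrate control and is erased in step 5. The step needs O-acylation of the sulfoxide to outrun [2+2] addition of the ketene to the alkene, and carboxylate capture to outrun arene capture of the thionium ion; the nucleophilic sulfoxide oxygen, the electron-poor alkene and the intramolecular ion pair secure this.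

**Step 5**
Reactants: 12 (4S)-3,3-dichloro-4-(3,4-dimethoxybenzyl)-5-(p-tolylthio)dihydrofuran-2(3H)-one
Product: 13 (R)-4-(3,4-dimethoxybenzyl)dihydrofuran-2(3H)-one
Conditions: Bu3SnH (5 equiv), AIBN (cat.), toluene, reflux
Reagents that add atoms: none
Why: Tin hydride radical chain reduction: both α-chlorines are replaced via the α-carbonyl radical and the arylthio group via stannyl attack at sulfur and an α-oxy radical, so both C5 epimers converge on one lactone while C4, never a radical centre, keeps its configuration.

**Step 6**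
Reactants: 13 (R)-4-(3,4-dimethoxybenzyl)dihydrofuran-2(3H)-one; 14 3-(benzyloxy)-4-methoxybenzaldehyde
Product: 16 (3S,4R)-3-[(3-benzyloxy-4-methoxyphenyl)(hydroxy)methyl]-4-(3,4-dimethoxybenzyl)dihydrofuran-2(3H)-one, via lithium lactone enolate 15 (not isolated)
Conditions: LDA (1.1 equiv), THF, −78 °C; then 14, −78 °C; aq. NH4Cl
Reagents that add atoms: none
Why: Aldol addition of the lactone lithium enolate, with the aldehyde approaching anti to the C4 benzyl group, should set the new ring stereocentre 3,4-trans (descriptor 3S only because of the carbinol substituent); the carbinol centre forms as a mixture that step 7 erases.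

**Step 7**
Reactants: 16 (3S,4R)-3-[(3-benzyloxy-4-methoxyphenyl)(hydroxy)methyl]-4-(3,4-dimethoxybenzyl)dihydrofuran-2(3H)-one
Product: 17 prestegane A
Conditions: H2 (3 atm), 10% Pd/C, AcOH, HClO4 (cat.), rt
Reagents that add atoms: none
Why: Catalytic hydrogenolysis cleaves both benzylic C–O bonds, the p-methoxy-activated secondary carbinol (acid-assisted) and the benzyl ether, without touching the ring stereocentres, and the trans lactone is also the thermodynamically favoured epimer.

**Compound list**
1 | 3,4-dimethoxybenzyl bromide | COc1ccc(CBr)cc1OC | starting material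
2 | ethynylmagnesium bromide | C#C[Mg]Br | starting material
3 | 1,2-dimethoxy-4-(prop-2-yn-1-yl)benzene | COc1ccc(CC#C)cc1OC | intermediate
4 | (1R,2S,5R)-menthyl (S)-p-toluenesulfinate | C[C@@H]1CC[C@H]([C@@H](C1)O[S@](=O)c2ccc(C)cc2)C(C)C | starting material
5 | [3-(3,4-dimethoxyphenyl)prop-1-yn-1-yl]magnesium bromide | COc1ccc(CC#C[Mg]Br)cc1OC | intermediate
6 | (S)-1,2-dimethoxy-4-[3-(p-tolylsulfinyl)prop-2-yn-1-yl]benzene | COc1ccc(CC#C[S@@](=O)c2ccc(C)cc2)cc1OC | intermediate
7 | (R,Z)-1,2-dimethoxy-4-[3-(p-tolylsulfinyl)prop-2-en-1-yl]benzene | COc1ccc(C/C=C\[S@@](=O)c2ccc(C)cc2)cc1OC | intermediate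
8 | trichloroacetyl chloride | ClC(Cl)(Cl)C(Cl)=O | starting material
9 | dichloroketene | ClC(Cl)=C=O | intermediate
10 | (Z)-alkenyl(p-tolyl)sulfonium 2,2-dichloro-1-oxidoethenyl oxide zwitterion (acyloxysulfonium enolate) | COc1ccc(C/C=C\[S@@+](OC([O-])=C(Cl)Cl)c2ccc(C)cc2)cc1OC | intermediate
11 | 2,2-dichloro-3-(3,4-dimethoxybenzyl)-4-(p-tolylsulfonio)but-3-enoate (thionium carboxylate) | COc1ccc(C[C@@H](C=[S+]c2ccc(C)cc2)C(Cl)(Cl)C([O-])=O)cc1OC | intermediate
12 | (4S)-3,3-dichloro-4-(3,4-dimethoxybenzyl)-5-(p-tolylthio)dihydrofuran-2(3H)-one (C5 epimers, 4,5-trans expected to predominate) | COc1ccc(C[C@H]2C(Sc3ccc(C)cc3)OC(=O)C2(Cl)Cl)cc1OC | intermediate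
13 | (R)-4-(3,4-dimethoxybenzyl)dihydrofuran-2(3H)-one | COc1ccc(C[C@H]2COC(=O)C2)cc1OC | intermediate
14 | 3-(benzyloxy)-4-methoxybenzaldehyde | COc1ccc(C=O)cc1OCc1ccccc1 | starting material
15 | lithium enolate of 13 | [Li]OC1=C[C@@H](Cc2ccc(OC)c(OC)c2)CO1 | intermediate
16 | (3S,4R)-3-[(3-benzyloxy-4-methoxyphenyl)(hydroxy)methyl]-4-(3,4-dimethoxybenzyl)dihydrofuran-2(3H)-one (carbinol epimers) | COc1ccc(C(O)[C@H]2C(=O)OC[C@@H]2Cc2ccc(OC)c(OC)c2)cc1OCc1ccccc1 | intermediate
17 | prestegane A, (3R,4R)-4-(3,4-dimethoxybenzyl)-3-(3-hydroxy-4-methoxybenzyl)dihydrofuran-2(3H)-one | COc1ccc(C[C@H]2C(=O)OC[C@@H]2Cc2ccc(OC)c(OC)c2)cc1O | target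

**Step count.** Total: 7 steps. Longest linear sequence: 7 steps (steps 1 to 7, fully linear).

**Steps most likely to fail**

1. Step 4. Chirality transfer from sulfur to C4 may be incomplete if the conformer with p-tolyl over the alkene competes. The ketene may also be consumed unproductively, or the thionium ion intercepted by the electron-rich veratryl ring. The fallback sets out from 1 and comes back at 13, using auxiliary-controlled alkylation instead of chirality transfer. Mono-tert-butyl succinate is coupled (PivCl, Et3N; then lithiated (R)-4-benzyloxazolidin-2-one) to give (R)-4-benzyl-3-(4-tert-butoxy-4-oxobutanoyl)oxazolidin-2-one F1. Its sodium enolate (NaHMDS, THF, −78 °C) is alkylated with 1 on the face away from the auxiliary benzyl group to give (R)-4-benzyl-3-[(R)-4-tert-butoxy-2-(3,4-dimethoxybenzyl)-4-oxobutanoyl]oxazolidin-2-one F2. LiBH4 (THF/MeOH, 0 °C) removes the auxiliary reductively to give tert-butyl (R)-4-(3,4-dimethoxyphenyl)-3-(hydroxymethyl)butanoate F3, and TFA in CH2Cl2 closes the lactone to 13.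

2. Step 3. The alkyne may be over-reduced to the saturated sulfoxide, the catalyst may be inhibited by sulfur, or the doubly activated CH2 may migrate (propargyl–allenyl or vinyl–allyl sulfoxide isomerisation, the latter opening a sigmatropic racemisation path at sulfur). The fallback sets out from 3 and comes back at 7, fixing the alkene geometry before sulfur is introduced. Alkyne 3 is iodinated (NIS, cat. AgNO3, acetone) to 4-(3-iodoprop-2-yn-1-yl)-1,2-dimethoxybenzene F4. Diimide reduction (2-nitrobenzenesulfonyl hydrazide, Et3N) gives (Z)-4-(3-iodoprop-2-en-1-yl)-1,2-dimethoxybenzene F5. Iodine–lithium exchange (t-BuLi, Et2O, −78 °C) with retention of geometry, transmetalation with MgBr2·OEt2 and Andersen substitution on 4 with inversion at sulfur give 7.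

3. Step 7. Acid may dehydrate the benzylic alcohol to the α-benzylidene lactone, whose hydrogenation from the open face would erode the trans relationship; cleavage of the carbinol C–O bond may also stall. The fallback sets out from 13 (with 14 as the source of the aryl unit) and comes back at 17, replacing aldol/hydrogenolysis by direct enolate alkylation. Aldehyde 14 is reduced (NaBH4, MeOH) to 3-(benzyloxy)-4-methoxybenzyl alcohol F6 and converted (PBr3, Et2O, 0 °C) into 3-(benzyloxy)-4-methoxybenzyl bromide F7. The lithium enolate of 13 (LiHMDS, THF/DMPU, −78 °C) is alkylated with F7 anti to the C4 substituent to give O-benzylprestegane A F8, and neutral hydrogenolysis (H2, Pd/C, EtOAc) of the benzyl ether gives 17.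

**Further compounds**
F1 | step 4 | (R)-4-benzyl-3-(4-tert-butoxy-4-oxobutanoyl)oxazolidin-2-one | CC(C)(C)OC(=O)CCC(=O)N1[C@H](Cc2ccccc2)COC1=O
F2 | step 4 | (R)-4-benzyl-3-[(R)-4-tert-butoxy-2-(3,4-dimethoxybenzyl)-4-oxobutanoyl]oxazolidin-2-one | CC(C)(C)OC(=O)C[C@@H](Cc1ccc(OC)c(OC)c1)C(=O)N1[C@H](Cc2ccccc2)COC1=O
F3 | step 4 | tert-butyl (R)-4-(3,4-dimethoxyphenyl)-3-(hydroxymethyl)butanoate | CC(C)(C)OC(=O)C[C@@H](Cc1ccc(OC)c(OC)c1)CO
F4 | step 3 | 4-(3-iodoprop-2-yn-1-yl)-1,2-dimethoxybenzene | COc1ccc(CC#CI)cc1OC
F5 | step 3 | (Z)-4-(3-iodoprop-2-en-1-yl)-1,2-dimethoxybenzene | COc1ccc(C/C=C\I)cc1OC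
F6 | step 7 | 3-(benzyloxy)-4-methoxybenzyl alcohol | COc1ccc(CO)cc1OCc1ccccc1
F7 | step 7 | 3-(benzyloxy)-4-methoxybenzyl bromide | COc1ccc(CBr)cc1OCc1ccccc1
F8 | step 7 | O-benzylprestegane A | COc1ccc(C[C@H]2C(=O)OC[C@@H]2Cc2ccc(OC)c(OC)c2)cc1OCc1ccccc1
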